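**Plan**

- Retrosynthesis: the C4 hydroxymethyl group is traced back to a methyl ester, the C2–Br and C6–Br bonds are cut (bromination ortho to the phenol), and the phenol is masked as its methyl ether.
- The ring bonds C1–C2 and C5–C6 are then cut. Arene C2–C5 map onto C3–C6 of a 4-bromo-2-pyrone-5-carboxylate, and arene C1 and C6 come from 1,1-dimethoxyethene.
- Enabling feature: the C1 oxygen is para to the C4 carbon substituent, and the C3 bromine (meta to oxygen, out of reach of electrophilic bromination) sits next to C4. This is the pattern of a coumalate-type pyrone with bromine on pyrone C4, whose diene termini C3 and C6 accept an oxygen-bearing two-carbon unit.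
- Forward: the pyrone ring is built first from dimethyl 3-oxopentanedioate and trimethyl orthoformate, and its 4-hydroxyl is exchanged for bromide. The benzene ring then arises by cycloaddition with loss of CO2 and methanol, followed by ether cleavage, double bromination and ester reduction.
- Stereochemistry: the target has no stereocentre; the bridgehead centres of the cycloadduct are transient.

Key step: step 3

Assumption: 1,1-dimethoxyethene is taken as a purchased reagent; if supply fails, dehydrobromination of bromoacetaldehyde dimethyl acetal with KOtBu would give it in one operation.

**Route**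

Step 1
Reactants: 1 dimethyl 3-oxopentanedioate; 2 trimethyl orthoformate
Product: 4 methyl 4-hydroxy-2-oxo-2H-pyran-5-carboxylate, via methoxymethylidene ketodiester 3 (not isolated)
Conditions: HC(OMe)3 (1.1 equiv), Ac2O (2.2 equiv), 130 °C; concentrate; then 2 M aq. HCl, 25 °C
Reagents that add atoms: water, O
Why: Acetic anhydride-promoted alkoxymethylenation of the active methylene of a β-keto ester (Claisen-type orthoester condensation) should give 3, and aqueous acid should then hydrolyse the enol ether and close the lactone onto the distal ester to give the 4-hydroxy-2-pyrone; the diester is symmetric, so no regiochemical question arises.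

Step 2
Reactants: 4 methyl 4-hydroxy-2-oxo-2H-pyran-5-carboxylate
Product: 5 methyl 4-bromo-2-oxo-2H-pyran-5-carboxylate
Conditions: POBr3 (1.5 equiv), MeCN, 70 °C; ice-water quench
Reagents that add atoms: phosphorus oxybromide, O=P(Br)(Br)Br
Why: Deoxybromination of a vinylogous acid, in which the 4-hydroxyl is phosphorylated and replaced by bromide through addition–elimination at C4, as is standard for 4-hydroxy-2-pyrones and 4-hydroxycoumarins; DMF is left out to avoid Vilsmeier formylation at pyrone C3.

Step 3
Reactants: 5 methyl 4-bromo-2-oxo-2H-pyran-5-carboxylate; 6 1,1-dimethoxyethene
Product: 9 methyl 2-bromo-4-methoxybenzoate, via bicyclic lactone cycloadduct 7 (not isolated), via dimethoxycyclohexadiene ester 8 (not isolated)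
Conditions: 6 (3 equiv), toluene, 25 → 110 °C, sealed tube
Reagents that add atoms: none
Why: The electron-poor pyrone 5 acts as the 4π component (C3 to C6) in an inverse-electron-demand Diels–Alder reaction with the electron-rich alkene 6 to give the bridged lactone 7, which expels CO2 by cycloreversion to diene 8, and 8 aromatises by 1,2-elimination of methanol. The closest known reaction type is the cycloaddition/CO2 extrusion of coumalate esters with ketene acetals and enol ethers, which gives 4-alkoxybenzoates. The six-membered carbocycle is closed intermolecularly by the [4+2] cycloaddition, the pyrone C6–CH2 and pyrone C3–C(OMe)2 bonds forming in one operation (possibly asynchronously), and this ring becomes the benzene ring. No stereocentre survives, since the two bridgehead centres of 7 are lost on aromatisation, so endo/exo and facial selectivity do not matter. The step needs regioselectivity: the nucleophilic CH2 terminus must bond to pyrone C6, which is β to the C5 ester and vinylogously conjugated to the lactone carbonyl, and this places the methoxy group para to the ester and the bromine ortho to it. The same double activation of C6 should let cycloaddition outrun addition–elimination at the brominated C4, which is activated by the lactone carbonyl alone.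

Step 4
Reactants: 9 methyl 2-bromo-4-methoxybenzoate
Product: 10 methyl 2-bromo-4-hydroxybenzoate
Conditions: BBr3 (2.5 equiv), CH2Cl2, −78 → 0 °C; ice-water quench
Reagents that add atoms: none
Why: Lewis acid-mediated aryl methyl ether cleavage (BBr3 demethylation) by O-complexation and SN2 attack of bromide on the methyl group; at or below 0 °C the methyl ester and the aryl bromide should stay intact.

Step 5
Reactants: 10 methyl 2-bromo-4-hydroxybenzoate
Product: 11 methyl 2,3,5-tribromo-4-hydroxybenzoate
Conditions: Br2 (2.2 equiv), AcOH, 25 → 50 °C; aq. Na2S2O3 quench
Reagents that add atoms: bromine, BrBr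
Why: Electrophilic aromatic bromination of a phenol in which the hydroxyl (ortho), the ester (meta) and the C2 bromine (ortho/para) all direct to C3 and C5 while the para position is blocked, as in the standard dibromination of 4-hydroxybenzoates.

Step 6
Reactants: 11 methyl 2,3,5-tribromo-4-hydroxybenzoate
Product: 12 2,3,6-tribromo-4-(hydroxymethyl)phenol
Conditions: iBu2AlH (4 equiv), THF–toluene, −78 → 0 °C; aq. potassium sodium tartrate
Reagents that add atoms: none
Why: Hydride reduction of the ester to the primary alcohol with excess diisobutylaluminium hydride, the first equivalent being consumed by the phenol; aryl bromides are inert to this reagent at low temperature, and esters bearing a free para-phenol are routinely reduced this way.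

**Compound list**

1 | dimethyl 3-oxopentanedioate | COC(=O)CC(=O)CC(=O)OC | starting material
2 | trimethyl orthoformate | COC(OC)OC | starting material
3 | dimethyl 2-(methoxymethylidene)-3-oxopentanedioate (E/Z mixture, not isolated) | COC=C(C(=O)OC)C(=O)CC(=O)OC | intermediate
4 | methyl 4-hydroxy-2-oxo-2H-pyran-5-carboxylate | COC(=O)C1=COC(=O)C=C1O | intermediate
5 | methyl 4-bromo-2-oxo-2H-pyran-5-carboxylate | COC(=O)C1=COC(=O)C=C1Br | intermediate
6 | 1,1-dimethoxyethene | C=C(OC)OC | starting material
7 | methyl 8-bromo-5,5-dimethoxy-3-oxo-2-oxabicyclo[2.2.2]oct-7-ene-7-carboxylate (racemic, not isolated) | O=C1OC2CC(OC)(OC)C1C(Br)=C2C(=O)OC | intermediate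
8 | methyl 6-bromo-4,4-dimethoxycyclohexa-1,5-diene-1-carboxylate (not isolated) | COC(=O)C1=CCC(OC)(OC)C=C1Br | intermediate
9 | methyl 2-bromo-4-methoxybenzoate | COC(=O)c1ccc(OC)cc1Br | intermediate
10 | methyl 2-bromo-4-hydroxybenzoate | COC(=O)c1ccc(O)cc1Br | intermediate
11 | methyl 2,3,5-tribromo-4-hydroxybenzoate | COC(=O)c1cc(Br)c(O)c(Br)c1Br | intermediate
12 | 2,3,6-tribromo-4-(hydroxymethyl)phenol | OCc1cc(Br)c(O)c(Br)c1Br | target

**Step count and risks**

Total step count: 6. Longest linear sequence: 6 steps (1 → 12).

Steps most likely to fail:

1. Step 3. The ketene acetal may add to the bromine-bearing pyrone C4 and expel bromide, or polymerise under traces of acid, faster than it cycloadds; methanol loss from the diene may also stall. The fallback sets out from 5 and uses a less nucleophilic two-carbon partner that needs no elimination. Heating 5 with ethoxyethyne (sold as a solution in hexanes) in toluene at 90–110 °C should give, with the same regiochemistry, the bicyclic diene lactone methyl 8-bromo-5-ethoxy-3-oxo-2-oxabicyclo[2.2.2]octa-5,7-diene-7-carboxylate F1. F1 should lose CO2 directly to give methyl 2-bromo-4-ethoxybenzoate F2. Cleavage of the ethyl ether with BBr3 in CH2Cl2 at −78 → 0 °C brings the sequence back to the route at 10.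

2. Step 2. Deoxybromination may stay incomplete, or the pyrone ring may be degraded by the HBr formed at the temperature required. The fallback sets out from 4 and separates activation from halide introduction. Tf2O and Et3N in CH2Cl2 at −78 °C should give methyl 2-oxo-4-(trifluoromethylsulfonyloxy)-2H-pyran-5-carboxylate F3. LiBr in acetone at 25–50 °C should then displace the triflate by addition–elimination at C4 under non-acidic conditions, coming back to the route at 5.

3. Step 6. Hydride addition to an ester deactivated by the para aluminium phenoxide may be slow, and forcing it may cause hydrodebromination or decomposition of the hydroxybenzyl alcohol on work-up. The fallback sets out from 11 and changes the carbonyl form and the hydride type. Saponification with NaOH in aqueous MeOH at reflux, then acidification, should give 2,3,5-tribromo-4-hydroxybenzoic acid F4. BH3·THF at 0 → 25 °C, an electrophilic hydride that reduces carboxylic acids selectively and tolerates the phenol and aryl bromides, should then reduce F4, coming back to the route at 12.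

**Further compounds**

F1 | step 3 | methyl 8-bromo-5-ethoxy-3-oxo-2-oxabicyclo[2.2.2]octa-5,7-diene-7-carboxylate (bicyclic diene lactone, racemic, not isolated) | O=C1OC2C=C(OCC)C1C(Br)=C2C(=O)OC
F2 | step 3 | methyl 2-bromo-4-ethoxybenzoate | CCOc1ccc(C(=O)OC)c(Br)c1
F3 | step 2 | methyl 2-oxo-4-(trifluoromethylsulfonyloxy)-2H-pyran-5-carboxylate | COC(=O)C1=COC(=O)C=C1OS(=O)(=O)C(F)(F)F
F4 | step 6 | 2,3,5-tribromo-4-hydroxybenzoic acid | OC(=O)c1cc(Br)c(O)c(Br)c1Br
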